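The question is how much target maple holds at 8.0 d, and which option still adds target.

| flask | starting material | reagent | protic impurity | temperature | remark | time |
|---|---|---|---|---|---|---|
| maple | 0.12 M | 0.096 M | 2.4 mM | 90 °C | the very flask that is asked about, followed so far |  |
| elm | 0.12 M | 0.096 M | 2.4 mM | 75 °C | run made earlier |  |
| flask | 0.12 M | 0.0960 M | 2.40 mM | 90 °C |  | 8.0 d |

| run | time / d | target / % | starting material / % |
|---|---|---|---|
| maple | 0.625 | 23.3 | 43.3 |
| maple | 1.67 | 39.3 | 28.9 |
| maple | 3.00 | 45.8 | 20.8 |
| maple | 5.00 | 47.7 | 18.4 |
| elm | 1.25 | 9.3 | 53.7 |
| elm | 4.00 | 31.5 | 32.3 |
| elm | 6.00 | 38.8 | 24.9 |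
| elm | 10.0 | 44.3 | 20.8 |

(scatter of a reading: 1 percentage point)

- red: at 8.0 d add reagent, 100% of the amount charged, then wait 4.0 d
- blue: at 8.0 d take out 90% of the target then present, then wait 4.0 d
- grey: at 8.0 d raise the temperature by 25 K, then wait 4.0 d
- violet: change nothing and wait 4.0 d more

- removed target is counted in
- additions bring no volume worth counting

* target, in percent of the starting material first charged, at 8.0 d
* the option that brings most further target ("none" if no option brings more than 2 percentage points) (red / blue / grey / violet / none)
* target present, with what was taken out counted in, in percent of the starting material first charged, after blue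
* target present, with what was taken out counted in, in percent of the starting material first charged, after violet

1. Maple and elm differ in temperature. Elm reads 38.8% target at 6.00 d and maple reads 39.3% at 1.67 d, so by these readings maple's clock runs about 3.59 times faster.

2. Both flasks hold less [reagent] than [starting material], which makes reagent the limiting reagent. If reagent and protic impurity each take one starting material, the same floor of 18.0% starting material awaits both flasks. Elm's 20.8% at 10.0 d corresponds to 2.78 d on maple's clock, and maple reads 20.8% at 3.00 d. So elm's last reading, with the same charges, stands where maple stood at about the same clock time, above maple's 18.4% at 5.00 d.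

3. In maple, by these readings, the excess of starting material over the floor shrinks between the second and third readings with a half-life of about 0.678 d. From 5.00 d to 8.0 d lie 4.42 such half-lives, and the excess at 5.00 d is already within the scatter of 1 percentage point.

4. The carried quantity is the yield per reagent: target made per starting material that the reagent charge can turn over, here 59.6% from maple's last reading. My own reckoning keeps about 47.7% target at 8.0 d. Red brings fresh reagent to the 18.0% starting material at the floor, which is worth 11 points if the same yield per reagent holds. Waiting, blue and grey show no gain in this reckoning.

5. The forecast gives 48.7%, red, 49.5% after blue and 48.9% after violet: “Red works under both readings.”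

6. Maple gives 48.0%, red adds 11 points, and blue and violet end at 48.1% and 48.1%.

    starting material + protic impurity → quenched substrate (k = 18.5 /M/h, Ea = 63.0 kJ/mol)
    starting material + reagent → intermediate + released group (k = 1.04 /M/h, Ea = 83.0 kJ/mol)
    intermediate → target (k = 0.0717 /h, Ea = 112 kJ/mol)
    intermediate → side product (k = 0.0474 /h, Ea = 114 kJ/mol)
    (constants at 90 °C)

The yield per reagent, read at 59.6%, lies below 100% mainly because the intermediate also goes to side product: the run without that step ends at 79.7% target against 48.0%. The neighbour charged with 0.48 M starting material has 0.200 equivalents of reagent, so the yield per reagent gives 11.9%, and that neighbour holds 12.0% target.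

The data were computed for an exercise; scatter was added.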